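**Plan**

- Retrosynthesis: the silyl ethers and the C4 oxidation level are adjusted last. The isoflavanone is traced to the isoflavone, ring C is opened at O1–C8a and C2–C3, and ring A is cut at C4a–C5 and C8–C8a into a benzyl bromoethynyl ketone and a ketene-acetal diene. The ynone is cut at C4–C4a and C3–C4 back to a chromene aldehyde.
- Enabling feature: ring A is a phloroglucinol whose three oxygens are all different (C5–OMe, C7–OH, C8a–O1) and surround the acyl-bearing C4a. A 1,1-dimethoxy-3-silyloxydiene writes OMe and OH onto an ynone, and a bromine on the ynone β-carbon marks C8a for O1.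
- Forward order: ring D (the dimethylpyran on ring B) by a propargyl Claisen cascade, chain extension to the bromoynone, ring A by Diels–Alder benzannulation, C2 by formylation, ring C by copper-catalysed enol O-arylation.
- Stereochemistry: C3 (R), the only stereocentre, is set by asymmetric transfer hydrogenation of the isoflavone with dynamic kinetic resolution (cis-3R,4R carbinol) and is kept when C4 is oxidised back to the ketone.
- C2 is added only after ring A, so the ynone carries no β-leaving group and ring C closes through an enol oxygen.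

Key step: step 9

Remark: 4,4-dimethoxybut-3-en-2-one is treated as a purchased ketene acetal.

**Route**

Step 1
Reactants: 1 3,4-dihydroxybenzaldehyde; 2 3-chloro-3-methylbut-1-yne
Product: 3 3-hydroxy-4-[(2-methylbut-3-yn-2-yl)oxy]benzaldehyde
Conditions: K2CO3 (1.05 equiv), KI, CuI (cat.), DMF, 60 °C
Reagents that add atoms: none
Why: Williamson-type O-propargylation (copper-assisted substitution of the tertiary propargylic chloride); one equivalent of weak base ionises only the 4-hydroxyl, which is para to the formyl group and much more acidic than the 3-hydroxyl, so the ether should form there.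

Step 2
Reactants: 3 3-hydroxy-4-[(2-methylbut-3-yn-2-yl)oxy]benzaldehyde
Product: 4 8-hydroxy-2,2-dimethyl-2H-chromene-6-carbaldehyde
Conditions: N,N-diethylaniline, 190 °C
Reagents that add atoms: none
Why: aromatic propargyl Claisen rearrangement followed by 1,5-hydrogen shift and oxa-6π electrocyclisation; the ether has only one free ortho position (C5 of the benzaldehyde), so ring D can fuse in one way only.

Step 3
Reactants: 4 8-hydroxy-2,2-dimethyl-2H-chromene-6-carbaldehyde
Product: 5 2,2-dimethyl-8-[(triisopropylsilyl)oxy]-2H-chromene-6-carbaldehyde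
Conditions: TIPSCl, imidazole, DMF, rt
Reagents that add atoms: chlorotriisopropylsilane, CC(C)[Si](Cl)(C(C)C)C(C)C
Why: standard imidazole-promoted silylation of a phenol; the bulky aryl triisopropylsilyl ether should withstand the ylide, the Grignard reagent and the dilute acid of the following steps.

Step 4
Reactants: 5 2,2-dimethyl-8-[(triisopropylsilyl)oxy]-2H-chromene-6-carbaldehyde
Product: 7 2-{2,2-dimethyl-8-[(triisopropylsilyl)oxy]-2H-chromen-6-yl}acetaldehyde, via methyl enol ether 6 (not isolated)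
Conditions: Ph3P(CH2OMe)Cl, KOtBu, THF, 0 °C; then 2 M HCl, THF, 45 °C
Reagents that add atoms: (methoxymethyl)triphenylphosphonium chloride, [Cl-].COC[P+](c1ccccc1)(c1ccccc1)c1ccccc1; water, O
Why: Wittig methoxymethylenation followed by acid hydrolysis of the enol ether is the standard one-carbon homologation of an aryl aldehyde to an arylacetaldehyde, and 2,2-dimethylchromenes and aryl silyl ethers are known to tolerate dilute aqueous acid.

Step 5
Reactants: 7 2-{2,2-dimethyl-8-[(triisopropylsilyl)oxy]-2H-chromen-6-yl}acetaldehyde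
Product: 8 1-{2,2-dimethyl-8-[(triisopropylsilyl)oxy]-2H-chromen-6-yl}but-3-yn-2-ol (racemic)
Conditions: HC≡CMgBr, THF, −78 to 0 °C; aq. NH4Cl
Reagents that add atoms: ethynylmagnesium bromide, C#C[Mg]Br
Why: 1,2-addition of an alkynyl Grignard reagent to an aldehyde at low temperature, where addition should outrun enolisation; the carbinol centre is formed racemic and is removed by oxidation in step 7.

Step 6
Reactants: 8 1-{2,2-dimethyl-8-[(triisopropylsilyl)oxy]-2H-chromen-6-yl}but-3-yn-2-ol (racemic)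
Product: 9 4-bromo-1-{2,2-dimethyl-8-[(triisopropylsilyl)oxy]-2H-chromen-6-yl}but-3-yn-2-ol (racemic)
Conditions: NBS, AgNO3 (10 mol %), acetone, rt, dark
Reagents that add atoms: N-bromosuccinimide, O=C1CCC(=O)N1Br
Why: silver-catalysed bromination of a terminal alkyne through its silver acetylide, which is expected to outpace attack of the reagent on the arene or on the ring D alkene in dry acetone; it is run at the alcohol stage so that no enolisable ynone meets the brominating agent.

Step 7
Reactants: 9 4-bromo-1-{2,2-dimethyl-8-[(triisopropylsilyl)oxy]-2H-chromen-6-yl}but-3-yn-2-ol (racemic)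
Product: 10 4-bromo-1-{2,2-dimethyl-8-[(triisopropylsilyl)oxy]-2H-chromen-6-yl}but-3-yn-2-one
Conditions: DMP, CH2Cl2, 0 °C
Reagents that add atoms: none
Why: Dess–Martin oxidation of a propargylic alcohol to the ynone under neutral conditions that leave the bromoalkyne, the benzylic CH2 and ring D untouched.

Step 8
Reactants: 11 4,4-dimethoxybut-3-en-2-one
Product: 12 1,1-dimethoxy-3-[(trimethylsilyl)oxy]buta-1,3-diene
Conditions: Me3SiOTf, Et3N, Et2O, 0 °C
Reagents that add atoms: trimethylsilyl trifluoromethanesulfonate, C[Si](C)(C)OS(=O)(=O)C(F)(F)F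
Why: soft enolisation and O-silylation of the methyl ketone (silyl dienol ether formation) gives the cross-conjugated ketene-acetal diene, the usual way to 1,1-dialkoxy-3-silyloxybutadienes.

Step 9
Reactants: 10 4-bromo-1-{2,2-dimethyl-8-[(triisopropylsilyl)oxy]-2H-chromen-6-yl}but-3-yn-2-one; 12 1,1-dimethoxy-3-[(trimethylsilyl)oxy]buta-1,3-diene
Product: 14 1-(2-bromo-4-hydroxy-6-methoxyphenyl)-2-{2,2-dimethyl-8-[(triisopropylsilyl)oxy]-2H-chromen-6-yl}ethan-1-one, via cyclohexa-1,4-diene cycloadduct 13 (not isolated)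
Conditions: toluene, rt to 60 °C; then 0.5 M HCl, THF, 0 °C
Reagents that add atoms: none
Why: The CH2 terminus of 12, the carbon with the largest HOMO coefficient because both the ketene acetal and the silyloxy group push electron density onto it, bonds to the bromine-bearing β-carbon of ynone 10 while the ketene-acetal carbon bonds to the α-carbon in a concerted but asynchronous normal-demand Diels–Alder reaction. Ring A is closed by this intermolecular [4+2] cycloaddition, which forms C8–C8a and C4a–C5 in one event and gives cyclohexa-1,4-diene 13; loss of methanol from the ketal carbon then aromatises the ring, and the dilute acid work-up turns the silyl enol ether oxygen into the C7 phenol. The closest known reactions are the benzannulations of 1,1-dialkoxy-3-silyloxybuta-1,3-dienes with alkynyl ketones and propiolates, which give 2-alkoxy-4-hydroxyaryl carbonyl compounds, and the Diels–Alder reactions of 3-bromopropiolates, in which the halogen stays on the ring. No stereocentre is formed. The step needs regioselectivity (OMe next to the acyl carbon, Br on the future C8a) and chemoselectivity for the alkyne: the first follows from the matched polarisation of the diene terminus and the ynone β-carbon, the second from the neutral thermal conditions, under which the ring D alkene, the aryl silyl ether and the enolisable CH2 of 10 are spectators and the ketone, having no β-leaving group, cannot eliminate.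

Step 10
Reactants: 14 1-(2-bromo-4-hydroxy-6-methoxyphenyl)-2-{2,2-dimethyl-8-[(triisopropylsilyl)oxy]-2H-chromen-6-yl}ethan-1-one
Product: 15 1-{2-bromo-6-methoxy-4-[(triisopropylsilyl)oxy]phenyl}-2-{2,2-dimethyl-8-[(triisopropylsilyl)oxy]-2H-chromen-6-yl}ethan-1-one
Conditions: TIPSCl, imidazole, DMF, rt
Reagents that add atoms: chlorotriisopropylsilane, CC(C)[Si](Cl)(C(C)C)C(C)C
Why: imidazole-promoted silylation of the only free phenol; masking C7–OH keeps ring A from becoming a phenoxide, which would deactivate the aryl bromide in the base-mediated steps that follow.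

Step 11
Reactants: 15 1-{2-bromo-6-methoxy-4-[(triisopropylsilyl)oxy]phenyl}-2-{2,2-dimethyl-8-[(triisopropylsilyl)oxy]-2H-chromen-6-yl}ethan-1-one
Product: 16 (Z)-1-{2-bromo-6-methoxy-4-[(triisopropylsilyl)oxy]phenyl}-2-{2,2-dimethyl-8-[(triisopropylsilyl)oxy]-2H-chromen-6-yl}-3-hydroxyprop-2-en-1-one
Conditions: HCO2Et, NaH, THF, 0 °C to rt; then 1 M HCl, 0 °C
Reagents that add atoms: ethyl formate, CCOC=O
Why: crossed Claisen condensation (C-formylation) of the deoxybenzoin enolate with ethyl formate, driven by deprotonation of the α-formyl ketone, which is obtained as its chelated Z-enol and supplies C2 together with the future O1.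

Step 12
Reactants: 16 (Z)-1-{2-bromo-6-methoxy-4-[(triisopropylsilyl)oxy]phenyl}-2-{2,2-dimethyl-8-[(triisopropylsilyl)oxy]-2H-chromen-6-yl}-3-hydroxyprop-2-en-1-one
Product: 17 3-{2,2-dimethyl-8-[(triisopropylsilyl)oxy]-2H-chromen-6-yl}-5-methoxy-7-[(triisopropylsilyl)oxy]-4H-chromen-4-one
Conditions: CuI (10 mol %), 1,10-phenanthroline (20 mol %), Cs2CO3, toluene, 80 °C
Reagents that add atoms: none
Why: copper-catalysed intramolecular Ullmann-type O-arylation of a 1,3-dicarbonyl enol, the known chromone-forming C–O coupling; the ortho carbonyl group activates the C–Br bond, both ring A oxygens are meta to it, and closure of the six-membered ring through the enol oxygen is the only feasible mode.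

Step 13
Reactants: 17 3-{2,2-dimethyl-8-[(triisopropylsilyl)oxy]-2H-chromen-6-yl}-5-methoxy-7-[(triisopropylsilyl)oxy]-4H-chromen-4-one
Product: 19 (3R,4R)-3-{2,2-dimethyl-8-[(triisopropylsilyl)oxy]-2H-chromen-6-yl}-5-methoxy-7-[(triisopropylsilyl)oxy]chroman-4-ol, via racemic isoflavanone 18 (not isolated)
Conditions: RuCl[(R,R)-TsDPEN](p-cymene) (3 mol %), HCO2H/Et3N (5:2), EtOAc, 40 °C
Reagents that add atoms: none
Why: Noyori–Ikariya asymmetric transfer hydrogenation of an isoflavone: conjugate hydride transfer gives isoflavanone 18, which racemises through its enol in the amine-containing medium while the catalyst reduces one enantiomer faster (dynamic kinetic resolution), hydride adding to C4 anti to the C3 aryl group; the (R,R) ligand is expected to set 4R, as for aryl alkyl ketones, and thereby 3R in the cis carbinol.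

Step 14
Reactants: 19 (3R,4R)-3-{2,2-dimethyl-8-[(triisopropylsilyl)oxy]-2H-chromen-6-yl}-5-methoxy-7-[(triisopropylsilyl)oxy]chroman-4-ol
Product: 20 (3R)-3-{2,2-dimethyl-8-[(triisopropylsilyl)oxy]-2H-chromen-6-yl}-5-methoxy-7-[(triisopropylsilyl)oxy]chroman-4-one
Conditions: DMP, CH2Cl2, 0 °C
Reagents that add atoms: none
Why: Dess–Martin oxidation of the benzylic carbinol under neutral, non-enolising conditions removes the C4 stereocentre and should leave the configuration at C3 untouched.

Step 15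
Reactants: 20 (3R)-3-{2,2-dimethyl-8-[(triisopropylsilyl)oxy]-2H-chromen-6-yl}-5-methoxy-7-[(triisopropylsilyl)oxy]chroman-4-one
Product: 21 (3R)-7-hydroxy-3-(8-hydroxy-2,2-dimethyl-2H-chromen-6-yl)-5-methoxychroman-4-one
Conditions: Bu4NF, AcOH (1:1), THF, 0 °C to rt
Reagents that add atoms: none
Why: fluoride-mediated cleavage of both aryl silyl ethers, buffered with acetic acid so that neither basic fluoride nor a free phenoxide can enolise the C3–H ketone and erode the stereocentre.

**Compound list**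

1 | 3,4-dihydroxybenzaldehyde | O=Cc1ccc(O)c(O)c1 | starting material
2 | 3-chloro-3-methylbut-1-yne | CC(C)(Cl)C#C | starting material
3 | 3-hydroxy-4-[(2-methylbut-3-yn-2-yl)oxy]benzaldehyde | O=Cc1ccc(OC(C)(C)C#C)c(O)c1 | intermediate
4 | 8-hydroxy-2,2-dimethyl-2H-chromene-6-carbaldehyde | O=Cc1cc(O)c2OC(C)(C)C=Cc2c1 | intermediate
5 | 2,2-dimethyl-8-[(triisopropylsilyl)oxy]-2H-chromene-6-carbaldehyde | O=Cc1cc(O[Si](C(C)C)(C(C)C)C(C)C)c2OC(C)(C)C=Cc2c1 | intermediate
6 | 6-(2-methoxyethenyl)-2,2-dimethyl-8-[(triisopropylsilyl)oxy]-2H-chromene (E/Z mixture) | COC=Cc1cc(O[Si](C(C)C)(C(C)C)C(C)C)c2OC(C)(C)C=Cc2c1 | intermediate (not isolated)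
7 | 2-{2,2-dimethyl-8-[(triisopropylsilyl)oxy]-2H-chromen-6-yl}acetaldehyde | O=CCc1cc(O[Si](C(C)C)(C(C)C)C(C)C)c2OC(C)(C)C=Cc2c1 | intermediate
8 | 1-{2,2-dimethyl-8-[(triisopropylsilyl)oxy]-2H-chromen-6-yl}but-3-yn-2-ol (racemic) | C#CC(O)Cc1cc(O[Si](C(C)C)(C(C)C)C(C)C)c2OC(C)(C)C=Cc2c1 | intermediate
9 | 4-bromo-1-{2,2-dimethyl-8-[(triisopropylsilyl)oxy]-2H-chromen-6-yl}but-3-yn-2-ol (racemic) | BrC#CC(O)Cc1cc(O[Si](C(C)C)(C(C)C)C(C)C)c2OC(C)(C)C=Cc2c1 | intermediate
10 | 4-bromo-1-{2,2-dimethyl-8-[(triisopropylsilyl)oxy]-2H-chromen-6-yl}but-3-yn-2-one | BrC#CC(=O)Cc1cc(O[Si](C(C)C)(C(C)C)C(C)C)c2OC(C)(C)C=Cc2c1 | intermediate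
11 | 4,4-dimethoxybut-3-en-2-one | CC(=O)C=C(OC)OC | starting material
12 | 1,1-dimethoxy-3-[(trimethylsilyl)oxy]buta-1,3-diene | C=C(O[Si](C)(C)C)C=C(OC)OC | intermediate
13 | 1-{2-bromo-6,6-dimethoxy-4-[(trimethylsilyl)oxy]cyclohexa-1,4-dien-1-yl}-2-{2,2-dimethyl-8-[(triisopropylsilyl)oxy]-2H-chromen-6-yl}ethan-1-one | COC1(OC)C=C(O[Si](C)(C)C)CC(Br)=C1C(=O)Cc1cc(O[Si](C(C)C)(C(C)C)C(C)C)c2OC(C)(C)C=Cc2c1 | intermediate (not isolated)
14 | 1-(2-bromo-4-hydroxy-6-methoxyphenyl)-2-{2,2-dimethyl-8-[(triisopropylsilyl)oxy]-2H-chromen-6-yl}ethan-1-one | COc1cc(O)cc(Br)c1C(=O)Cc1cc(O[Si](C(C)C)(C(C)C)C(C)C)c2OC(C)(C)C=Cc2c1 | intermediate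
15 | 1-{2-bromo-6-methoxy-4-[(triisopropylsilyl)oxy]phenyl}-2-{2,2-dimethyl-8-[(triisopropylsilyl)oxy]-2H-chromen-6-yl}ethan-1-one | COc1cc(O[Si](C(C)C)(C(C)C)C(C)C)cc(Br)c1C(=O)Cc1cc(O[Si](C(C)C)(C(C)C)C(C)C)c2OC(C)(C)C=Cc2c1 | intermediate
16 | (Z)-1-{2-bromo-6-methoxy-4-[(triisopropylsilyl)oxy]phenyl}-2-{2,2-dimethyl-8-[(triisopropylsilyl)oxy]-2H-chromen-6-yl}-3-hydroxyprop-2-en-1-one | COc1cc(O[Si](C(C)C)(C(C)C)C(C)C)cc(Br)c1C(=O)/C(=C\O)c1cc(O[Si](C(C)C)(C(C)C)C(C)C)c2OC(C)(C)C=Cc2c1 | intermediate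
17 | 3-{2,2-dimethyl-8-[(triisopropylsilyl)oxy]-2H-chromen-6-yl}-5-methoxy-7-[(triisopropylsilyl)oxy]-4H-chromen-4-one | COc1cc(O[Si](C(C)C)(C(C)C)C(C)C)cc2OC=C(c3cc(O[Si](C(C)C)(C(C)C)C(C)C)c4OC(C)(C)C=Cc4c3)C(=O)c12 | intermediate
18 | 3-{2,2-dimethyl-8-[(triisopropylsilyl)oxy]-2H-chromen-6-yl}-5-methoxy-7-[(triisopropylsilyl)oxy]chroman-4-one (racemic) | COc1cc(O[Si](C(C)C)(C(C)C)C(C)C)cc2OCC(c3cc(O[Si](C(C)C)(C(C)C)C(C)C)c4OC(C)(C)C=Cc4c3)C(=O)c12 | intermediate (not isolated)
19 | (3R,4R)-3-{2,2-dimethyl-8-[(triisopropylsilyl)oxy]-2H-chromen-6-yl}-5-methoxy-7-[(triisopropylsilyl)oxy]chroman-4-ol (cis) | COc1cc(O[Si](C(C)C)(C(C)C)C(C)C)cc2c1[C@H](O)[C@H](c1cc(O[Si](C(C)C)(C(C)C)C(C)C)c3c(c1)C=CC(C)(C)O3)CO2 | intermediate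
20 | (3R)-3-{2,2-dimethyl-8-[(triisopropylsilyl)oxy]-2H-chromen-6-yl}-5-methoxy-7-[(triisopropylsilyl)oxy]chroman-4-one | COc1cc(O[Si](C(C)C)(C(C)C)C(C)C)cc2c1C(=O)[C@H](c1cc(O[Si](C(C)C)(C(C)C)C(C)C)c3c(c1)C=CC(C)(C)O3)CO2 | intermediate
21 | (3R)-7-hydroxy-3-(8-hydroxy-2,2-dimethyl-2H-chromen-6-yl)-5-methoxychroman-4-one | COc1cc(O)cc2c1C(=O)[C@H](c1cc(O)c3c(c1)C=CC(C)(C)O3)CO2 | target

**Step count and risks**

Total: 15 steps. Longest linear sequence: 14 steps (steps 1–7 and 9–15; step 8 is a one-step side branch).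

Steps most likely to fail:

1. Step 9 (key step). The ketene-acetal terminus may add to the bromoalkyne stepwise, and the zwitterion may then expel bromide or oligomerise instead of closing the ring, so that the cyclohexadiene never forms. The fallback sets out from 7 and returns at 15, bringing ring A in as a preformed arene. 3-Bromo-5-methoxyphenol is silylated (TIPSCl, imidazole, DMF) to 1-bromo-3-methoxy-5-[(triisopropylsilyl)oxy]benzene F1. Directed ortho-metalation of F1 between Br and OMe with lithium 2,2,6,6-tetramethylpiperidide (THF, −78 °C) and addition of the aryllithium to aldehyde 7 should give 1-{2-bromo-6-methoxy-4-[(triisopropylsilyl)oxy]phenyl}-2-{2,2-dimethyl-8-[(triisopropylsilyl)oxy]-2H-chromen-6-yl}ethan-1-ol F2 (racemic). Dess–Martin oxidation of F2 gives 15.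

2. Step 13. Conjugate hydride transfer to the hindered, electron-rich chromenone may stall, or the peri methoxy group may lower the facial discrimination at C4, so that the enantiomeric purity at C3 falls short. The fallback sets out from 17 and returns at 20. 1,4-Reduction of 17 with LiBH(s-Bu)3 (THF, −78 °C) and trapping of the enolate with Me3SiCl give the silyl enol ether 3-{2,2-dimethyl-8-[(triisopropylsilyl)oxy]-2H-chromen-6-yl}-5-methoxy-7-[(triisopropylsilyl)oxy]-4-[(trimethylsilyl)oxy]-2H-chromene F3. Catalytic enantioselective protonation of F3 (BINOL-derived N-triflyl thiophosphoramide, phenol as stoichiometric proton source, toluene, rt; the catalyst enantiomer that delivers the 3R ketone) gives 20 directly, without passing through the carbinol.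

3. Step 12. Under the basic coupling conditions the α-formyl ketone may lose its formyl group by retro-Claisen cleavage and the ring A silyl ether may be cleaved, which would stop the C–O coupling. The fallback sets out from 15 and returns at 17, closing ring C from a phenol instead. Miyaura borylation of 15 (B2pin2, Pd(dppf)Cl2, KOAc, dioxane, 80 °C) gives 1-{2-methoxy-6-(4,4,5,5-tetramethyl-1,3,2-dioxaborolan-2-yl)-4-[(triisopropylsilyl)oxy]phenyl}-2-{2,2-dimethyl-8-[(triisopropylsilyl)oxy]-2H-chromen-6-yl}ethan-1-one F4. Buffered oxidation (aq. H2O2, THF, pH 7, 0 °C) gives 1-{2-hydroxy-6-methoxy-4-[(triisopropylsilyl)oxy]phenyl}-2-{2,2-dimethyl-8-[(triisopropylsilyl)oxy]-2H-chromen-6-yl}ethan-1-one F5. Condensation of F5 with Me2NCH(OMe)2 (toluene, 90 °C), the classical deoxybenzoin route to isoflavones, gives 17.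

**Further compounds**

F1 | step 9 | 1-bromo-3-methoxy-5-[(triisopropylsilyl)oxy]benzene | COc1cc(Br)cc(O[Si](C(C)C)(C(C)C)C(C)C)c1
F2 | step 9 | 1-{2-bromo-6-methoxy-4-[(triisopropylsilyl)oxy]phenyl}-2-{2,2-dimethyl-8-[(triisopropylsilyl)oxy]-2H-chromen-6-yl}ethan-1-ol (racemic) | COc1cc(O[Si](C(C)C)(C(C)C)C(C)C)cc(Br)c1C(O)Cc1cc(O[Si](C(C)C)(C(C)C)C(C)C)c2OC(C)(C)C=Cc2c1
F3 | step 13 | 3-{2,2-dimethyl-8-[(triisopropylsilyl)oxy]-2H-chromen-6-yl}-5-methoxy-7-[(triisopropylsilyl)oxy]-4-[(trimethylsilyl)oxy]-2H-chromene | COc1cc(O[Si](C(C)C)(C(C)C)C(C)C)cc2OCC(c3cc(O[Si](C(C)C)(C(C)C)C(C)C)c4OC(C)(C)C=Cc4c3)=C(O[Si](C)(C)C)c12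
F4 | step 12 | 1-{2-methoxy-6-(4,4,5,5-tetramethyl-1,3,2-dioxaborolan-2-yl)-4-[(triisopropylsilyl)oxy]phenyl}-2-{2,2-dimethyl-8-[(triisopropylsilyl)oxy]-2H-chromen-6-yl}ethan-1-one | COc1cc(O[Si](C(C)C)(C(C)C)C(C)C)cc(B2OC(C)(C)C(C)(C)O2)c1C(=O)Cc1cc(O[Si](C(C)C)(C(C)C)C(C)C)c2OC(C)(C)C=Cc2c1
F5 | step 12 | 1-{2-hydroxy-6-methoxy-4-[(triisopropylsilyl)oxy]phenyl}-2-{2,2-dimethyl-8-[(triisopropylsilyl)oxy]-2H-chromen-6-yl}ethan-1-one | COc1cc(O[Si](C(C)C)(C(C)C)C(C)C)cc(O)c1C(=O)Cc1cc(O[Si](C(C)C)(C(C)C)C(C)C)c2OC(C)(C)C=Cc2c1
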